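## Retrosynthetic overview

1. The target comes from O-debenzylation (H2, Pd/C) of its 5,7,4'-tri-O-benzyl ether, which comes from acetylation of the 3-OH, freed by DDQ cleavage of a 3-O-PMB ether.
2. Ring C, the only ring built, closes by a catalyst-controlled 6-endo intramolecular oxa-Michael addition of the 2'-phenol onto a (Z)-α-(PMB-oxy)chalcone. The catalyst sets C2, and protonation to the 2,3-trans isomer sets C3.
3. The chalcone comes from an aryl–acyl bond between a ring A bromophenol (used as its dimetalated form) and a ring B α-alkoxycinnamic Weinreb amide.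
4. The ring A fragment comes from methyl 4-O-methylgallate: benzylation, ester to aldehyde, Dakin-type oxidation, then ortho-bromination (the two ortho positions are equivalent by symmetry).
5. The ring B fragment comes from 4-hydroxybenzaldehyde and a PMB-oxy phosphonoacetate (diazo transfer, O–H insertion) by Horner–Wadsworth–Emmons olefination, then Weinreb amidation. Rings A and B are bought as arenes.

Assumption: methyl 3,5-dihydroxy-4-methoxybenzoate is taken as a purchasable starting material, and the facial sense of the cinchona catalyst in step 12 is assigned by analogy with ester-activated chalcones, not from precedent on this α-alkoxy substrate (the quinine-derived pseudoenantiomer gives the antipode if the sense proves opposite).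

## Route

Step 1
Reactants: 1 methyl 3,5-dihydroxy-4-methoxybenzoate
Product: 2 methyl 3,5-bis(benzyloxy)-4-methoxybenzoate
Conditions: BnBr (2.3 equiv), K2CO3, DMF, 60 °C
Reagents that add atoms: benzyl bromide, BrCc1ccccc1
Why: Williamson etherification masks the two phenols that become O-5 and O-7 as hydrogenolysable benzyl ethers while the ester is untouched.

Step 2
Reactants: 2 methyl 3,5-bis(benzyloxy)-4-methoxybenzoate
Product: 3 [3,5-bis(benzyloxy)-4-methoxyphenyl]methanol
Conditions: LiAlH4, THF, 0 °C → rt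
Reagents that add atoms: none
Why: Hydride reduction of the ester gives the benzylic alcohol, and aryl benzyl and methyl ethers are inert to LiAlH4.

Step 3
Reactants: 3 [3,5-bis(benzyloxy)-4-methoxyphenyl]methanol
Product: 4 3,5-bis(benzyloxy)-4-methoxybenzaldehyde
Conditions: MnO2 (activated, excess), CH2Cl2, rt
Reagents that add atoms: none
Why: Chemoselective benzylic alcohol oxidation with MnO2 stops cleanly at the aldehyde.

Step 4
Reactants: 4 3,5-bis(benzyloxy)-4-methoxybenzaldehyde
Product: 6 3,5-bis(benzyloxy)-4-methoxyphenol, via aryl formate 5 (not isolated)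
Conditions: mCPBA, CH2Cl2, 0 °C → rt; then MeOH, Et3N (3 equiv), rt
Reagents that add atoms: mCPBA, OOC(=O)c1cccc(Cl)c1
Why: Baeyer–Villiger (Dakin-type) oxidation, in which the electron-rich 3,4,5-trialkoxyaryl group migrates in preference to hydrogen, gives the formate, and amine-promoted methanolysis frees the symmetric phenol.

Step 5
Reactants: 6 3,5-bis(benzyloxy)-4-methoxyphenol
Product: 7 3,5-bis(benzyloxy)-2-bromo-4-methoxyphenol
Conditions: NBS (1.0 equiv), CH2Cl2, −40 → 0 °C
Reagents that add atoms: N-bromosuccinimide, BrN1C(=O)CCC1=O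
Why: Electrophilic aromatic bromination goes ortho to the free phenol because the para position carries the methoxy group, and the two ortho positions are equivalent by symmetry, so one regioisomer forms.

Step 6
Reactants: 8 triethyl phosphonoacetate
Product: 9 ethyl 2-diazo-2-(diethoxyphosphoryl)acetate
Conditions: NaH, 4-acetamidobenzenesulfonyl azide, THF, 0 °C → rt
Reagents that add atoms: 4-acetamidobenzenesulfonyl azide, CC(=O)Nc1ccc(cc1)S(=O)(=O)N=[N+]=[N-]
Why: Regitz diazo transfer to the sodium enolate of the doubly activated methylene gives the stabilised diazo phosphonoacetate.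

Step 7
Reactants: 9 ethyl 2-diazo-2-(diethoxyphosphoryl)acetate
Product: 10 ethyl 2-(diethoxyphosphoryl)-2-[(4-methoxybenzyl)oxy]acetate (racemic)
Conditions: 4-methoxybenzyl alcohol (1.2 equiv), Rh2(OAc)4 (1 mol %), toluene, 80 °C
Reagents that add atoms: 4-methoxybenzyl alcohol, COc1ccc(CO)cc1
Why: Rhodium carbenoid O–H insertion into the alcohol installs the PMB-protected oxygen that becomes O-3, and the racemic centre formed is erased in step 9.

Step 8
Reactants: 11 4-hydroxybenzaldehyde
Product: 12 4-(benzyloxy)benzaldehyde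
Conditions: BnBr (1.1 equiv), K2CO3, DMF, rt
Reagents that add atoms: benzyl bromide, BrCc1ccccc1
Why: Williamson etherification protects the future 4'-OH with the same hydrogenolysable group used on ring A.

Step 9
Reactants: 10 ethyl 2-(diethoxyphosphoryl)-2-[(4-methoxybenzyl)oxy]acetate; 12 4-(benzyloxy)benzaldehyde
Product: 13 ethyl (2Z)-3-[4-(benzyloxy)phenyl]-2-[(4-methoxybenzyl)oxy]prop-2-enoate
Conditions: NaH, THF, 0 °C → rt; chromatography (minor E isomer removed or isomerised with cat. I2)
Reagents that add atoms: none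
Why: Horner–Wadsworth–Emmons olefination of the α-alkoxy phosphonate gives the enol ether acrylate with the aryl group trans to the ester (Z) as the major, thermodynamically preferred isomer.

Step 10
Reactants: 13 ethyl (2Z)-3-[4-(benzyloxy)phenyl]-2-[(4-methoxybenzyl)oxy]prop-2-enoate
Product: 14 (2Z)-3-[4-(benzyloxy)phenyl]-N-methoxy-2-[(4-methoxybenzyl)oxy]-N-methylprop-2-enamide
Conditions: MeNH(OMe)·HCl (1.5 equiv), i-PrMgCl (3 equiv), THF, −20 → 0 °C
Reagents that add atoms: N,O-dimethylhydroxylamine hydrochloride, CNOC.Cl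
Why: Aminolysis of the ester by the magnesium amide gives the Weinreb amide, and the electron-rich, fully substituted alkene does not undergo conjugate addition.

Step 11
Reactants: 7 3,5-bis(benzyloxy)-2-bromo-4-methoxyphenol; 14 (2Z)-3-[4-(benzyloxy)phenyl]-N-methoxy-2-[(4-methoxybenzyl)oxy]-N-methylprop-2-enamide
Product: 16 (2Z)-1-[2,4-bis(benzyloxy)-6-hydroxy-3-methoxyphenyl]-3-[4-(benzyloxy)phenyl]-2-[(4-methoxybenzyl)oxy]prop-2-en-1-one, via lithiated sodium phenoxide 15 (not isolated)
Conditions: 7 (1.2 equiv), NaH, THF, 0 °C; t-BuLi (2.1 equiv), −78 °C; then 14, −78 → −30 °C; AcOH then aq NH4Cl at −78 °C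
Reagents that add atoms: none
Why: Bromine–lithium exchange on the phenoxide followed by Weinreb ketone synthesis forms the aryl ketone in one step, because the chelated tetrahedral adduct prevents over-addition and keeps the enone masked from the phenoxide until the cold acidic quench.

Step 12
Reactants: 16 (2Z)-1-[2,4-bis(benzyloxy)-6-hydroxy-3-methoxyphenyl]-3-[4-(benzyloxy)phenyl]-2-[(4-methoxybenzyl)oxy]prop-2-en-1-one
Product: 17 (2R,3R)-5,7-bis(benzyloxy)-2-[4-(benzyloxy)phenyl]-6-methoxy-3-[(4-methoxybenzyl)oxy]-2,3-dihydro-4H-chromen-4-one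
Conditions: N-[3,5-bis(trifluoromethyl)phenyl]-N'-[(9R)-6'-methoxycinchonan-9-yl]thiourea (quinidine-derived, 10–20 mol %), toluene, 0 °C → rt, 48 h; recrystallise to raise ee
Reagents that add atoms: none
Why: Enantioselective 6-endo-trig intramolecular oxa-Michael addition, in which the quinuclidine ion-pairs the phenoxide and the thiourea binds the enone carbonyl so that one face of the β-carbon is attacked to set C2, while C3 is set by protonation and amine-mediated equilibration to the diequatorial 2,3-trans isomer.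

Step 13
Reactants: 17 (2R,3R)-5,7-bis(benzyloxy)-2-[4-(benzyloxy)phenyl]-6-methoxy-3-[(4-methoxybenzyl)oxy]-2,3-dihydro-4H-chromen-4-one
Product: 18 (2R,3R)-5,7-bis(benzyloxy)-2-[4-(benzyloxy)phenyl]-3-hydroxy-6-methoxy-2,3-dihydro-4H-chromen-4-one
Conditions: DDQ (1.3 equiv), CH2Cl2/pH 7 buffer (10:1), 0 °C
Reagents that add atoms: none
Why: Oxidative PMB ether cleavage by DDQ is selective for the electron-rich 4-methoxybenzyl group over the plain benzyl ethers and is neutral, so neither stereocentre is disturbed.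

Step 14
Reactants: 18 (2R,3R)-5,7-bis(benzyloxy)-2-[4-(benzyloxy)phenyl]-3-hydroxy-6-methoxy-2,3-dihydro-4H-chromen-4-one
Product: 19 (2R,3R)-5,7-bis(benzyloxy)-2-[4-(benzyloxy)phenyl]-6-methoxy-4-oxo-3,4-dihydro-2H-chromen-3-yl acetate
Conditions: Ac2O, pyridine, DMAP (cat.), CH2Cl2, 0 °C → rt
Reagents that add atoms: acetic anhydride, CC(=O)OC(C)=O
Why: DMAP-catalysed acylation hits the only free hydroxyl because every phenol is still benzylated, and the trans isomer is the thermodynamic one, so the mild base does not scramble C3.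

Step 15
Reactants: 19 (2R,3R)-5,7-bis(benzyloxy)-2-[4-(benzyloxy)phenyl]-6-methoxy-4-oxo-3,4-dihydro-2H-chromen-3-yl acetate
Product: 20 (2R,3R)-5,7-dihydroxy-2-(4-hydroxyphenyl)-6-methoxy-4-oxo-3,4-dihydro-2H-chromen-3-yl acetate (6-methoxyaromadendrin 3-O-acetate)
Conditions: H2 (1 atm), 10% Pd/C, EtOAc/THF, rt, stop at full conversion
Reagents that add atoms: none
Why: Catalytic hydrogenolysis removes the three aryl benzyl ethers under neutral conditions that leave the acetate, the ketone, the aryl methyl ether and both stereocentres intact.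

## Compound list

1 | methyl 3,5-dihydroxy-4-methoxybenzoate | COC(=O)c1cc(O)c(OC)c(O)c1 | starting material
2 | methyl 3,5-bis(benzyloxy)-4-methoxybenzoate | COC(=O)c1cc(OCc2ccccc2)c(OC)c(OCc2ccccc2)c1 | intermediate
3 | [3,5-bis(benzyloxy)-4-methoxyphenyl]methanol | OCc1cc(OCc2ccccc2)c(OC)c(OCc2ccccc2)c1 | intermediate
4 | 3,5-bis(benzyloxy)-4-methoxybenzaldehyde | O=Cc1cc(OCc2ccccc2)c(OC)c(OCc2ccccc2)c1 | intermediate
5 | 3,5-bis(benzyloxy)-4-methoxyphenyl formate (not isolated) | O=COc1cc(OCc2ccccc2)c(OC)c(OCc2ccccc2)c1 | intermediate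
6 | 3,5-bis(benzyloxy)-4-methoxyphenol | Oc1cc(OCc2ccccc2)c(OC)c(OCc2ccccc2)c1 | intermediate
7 | 3,5-bis(benzyloxy)-2-bromo-4-methoxyphenol | Oc1cc(OCc2ccccc2)c(OC)c(OCc2ccccc2)c1Br | intermediate
8 | triethyl phosphonoacetate | CCOC(=O)CP(=O)(OCC)OCC | starting material
9 | ethyl 2-diazo-2-(diethoxyphosphoryl)acetate | CCOC(=O)C(=[N+]=[N-])P(=O)(OCC)OCC | intermediate
10 | ethyl 2-(diethoxyphosphoryl)-2-[(4-methoxybenzyl)oxy]acetate (racemic) | CCOC(=O)C(OCc1ccc(OC)cc1)P(=O)(OCC)OCC | intermediate
11 | 4-hydroxybenzaldehyde | O=Cc1ccc(O)cc1 | starting material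
12 | 4-(benzyloxy)benzaldehyde | O=Cc1ccc(OCc2ccccc2)cc1 | intermediate
13 | ethyl (2Z)-3-[4-(benzyloxy)phenyl]-2-[(4-methoxybenzyl)oxy]prop-2-enoate | CCOC(=O)/C(OCc1ccc(OC)cc1)=C/c1ccc(OCc2ccccc2)cc1 | intermediate
14 | (2Z)-3-[4-(benzyloxy)phenyl]-N-methoxy-2-[(4-methoxybenzyl)oxy]-N-methylprop-2-enamide | CON(C)C(=O)/C(OCc1ccc(OC)cc1)=C/c1ccc(OCc2ccccc2)cc1 | intermediate
15 | sodium 3,5-bis(benzyloxy)-2-lithio-4-methoxyphenolate (not isolated) | [Li]c1c(O[Na])cc(OCc2ccccc2)c(OC)c1OCc1ccccc1 | intermediate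
16 | (2Z)-1-[2,4-bis(benzyloxy)-6-hydroxy-3-methoxyphenyl]-3-[4-(benzyloxy)phenyl]-2-[(4-methoxybenzyl)oxy]prop-2-en-1-one | COc1c(OCc2ccccc2)cc(O)c(C(=O)/C(OCc2ccc(OC)cc2)=C/c2ccc(OCc3ccccc3)cc2)c1OCc1ccccc1 | intermediate
17 | (2R,3R)-5,7-bis(benzyloxy)-2-[4-(benzyloxy)phenyl]-6-methoxy-3-[(4-methoxybenzyl)oxy]-2,3-dihydro-4H-chromen-4-one | COc1c(OCc2ccccc2)cc2c(c1OCc1ccccc1)C(=O)[C@H](OCc1ccc(OC)cc1)[C@@H](c1ccc(OCc3ccccc3)cc1)O2 | intermediate
18 | (2R,3R)-5,7-bis(benzyloxy)-2-[4-(benzyloxy)phenyl]-3-hydroxy-6-methoxy-2,3-dihydro-4H-chromen-4-one | COc1c(OCc2ccccc2)cc2c(c1OCc1ccccc1)C(=O)[C@H](O)[C@@H](c1ccc(OCc3ccccc3)cc1)O2 | intermediate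
19 | (2R,3R)-5,7-bis(benzyloxy)-2-[4-(benzyloxy)phenyl]-6-methoxy-4-oxo-3,4-dihydro-2H-chromen-3-yl acetate | COc1c(OCc2ccccc2)cc2c(c1OCc1ccccc1)C(=O)[C@H](OC(C)=O)[C@@H](c1ccc(OCc3ccccc3)cc1)O2 | intermediate
20 | (2R,3R)-5,7-dihydroxy-2-(4-hydroxyphenyl)-6-methoxy-4-oxo-3,4-dihydro-2H-chromen-3-yl acetate (6-methoxyaromadendrin 3-O-acetate) | COc1c(O)cc2c(c1O)C(=O)[C@H](OC(C)=O)[C@@H](c1ccc(O)cc1)O2 | target

## Step count and risks

Total step count: 15.
Longest linear sequence: 10 (steps 1–5, then 11–15). The other arms are steps 6, 7, 9, 10 and steps 8, 9, 10 before the junction at step 11.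

Steps most likely to fail:

**Step 12 (enantioselective oxa-Michael).** The α-alkoxy enone is a weaker acceptor and a weaker hydrogen-bond partner than the ester-activated chalcones for which this catalyst class is proven, so rate or ee may be poor. The fallback sets out from 16 and gives up catalyst control. Compound 16 is cyclised under thermodynamic conditions (NaOAc, EtOH, 60 °C) to the racemic trans product, a 1:1 mixture of 17 and (2S,3S)-5,7-bis(benzyloxy)-2-[4-(benzyloxy)phenyl]-6-methoxy-3-[(4-methoxybenzyl)oxy]-2,3-dihydro-4H-chromen-4-one F1. The two are separated by preparative chiral SFC on an amylose tris(3,5-dimethylphenylcarbamate) phase. The unwanted enantiomer is re-racemised through the reversible ring opening to 16 (K2CO3, MeOH/THF, 50 °C) and resubmitted. The fallback comes back to the route at 17.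

**Step 11 (dianion acylation).** The doubly ortho-substituted aryl dianion may be too aggregated or too hindered to add to the α,α-disubstituted Weinreb amide. The fallback sets out from 6 and 13 and forms the aryl–acyl bond by rearrangement instead of organometallic addition. Ester 13 is saponified (LiOH, THF/H2O) to (2Z)-3-[4-(benzyloxy)phenyl]-2-[(4-methoxybenzyl)oxy]prop-2-enoic acid F2. This acid is esterified with phenol 6 (EDC·HCl, DMAP, CH2Cl2) to 3,5-bis(benzyloxy)-4-methoxyphenyl (2Z)-3-[4-(benzyloxy)phenyl]-2-[(4-methoxybenzyl)oxy]prop-2-enoate F3. Photo-Fries rearrangement (300 nm, benzene/MeCN) then moves the acyl group to an ortho carbon, the only open position because para is blocked and both ortho sites are equivalent. Catalytic I2 restores the Z geometry if light has scrambled it. The fallback comes back to the route at 16.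

**Step 15 (global hydrogenolysis).** Over-reduction (cleavage of the benzylic C2–O1 bond or reduction of the ketone) or a slow 5-O-benzyl removal is possible. The fallback sets out from 19 and replaces reduction by Lewis-acid dealkylation: BCl3 with pentamethylbenzene as benzyl-cation scavenger, CH2Cl2, −78 °C, then MeOH quench. This spares the acetate, the ketone, the C2–O1 bond and, at this temperature, the 6-methoxy group. It gives 20 directly and makes no new compound (F0).

## Further compounds

F1 | step 12 | (2S,3S)-5,7-bis(benzyloxy)-2-[4-(benzyloxy)phenyl]-6-methoxy-3-[(4-methoxybenzyl)oxy]-2,3-dihydro-4H-chromen-4-one | COc1c(OCc2ccccc2)cc2c(c1OCc1ccccc1)C(=O)[C@@H](OCc1ccc(OC)cc1)[C@H](c1ccc(OCc3ccccc3)cc1)O2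
F2 | step 11 | (2Z)-3-[4-(benzyloxy)phenyl]-2-[(4-methoxybenzyl)oxy]prop-2-enoic acid | OC(=O)/C(OCc1ccc(OC)cc1)=C/c1ccc(OCc2ccccc2)cc1
F3 | step 11 | 3,5-bis(benzyloxy)-4-methoxyphenyl (2Z)-3-[4-(benzyloxy)phenyl]-2-[(4-methoxybenzyl)oxy]prop-2-enoate | COc1c(OCc2ccccc2)cc(OC(=O)/C(OCc2ccc(OC)cc2)=C/c2ccc(OCc3ccccc3)cc2)cc1OCc1ccccc1
F0 | step 15 | none | none
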